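**Retrosynthetic overview**
- The target is traced back to an aryl enone carrying three benzyl ethers; one acidic hydrogenation removes the C=C, reduces the aryl C=O to CH2 and cleaves all O-benzyl groups.
- The enone comes from dehydration of the product of the key intermolecular aldol addition: the lithium enolate of 3,5-bis(benzyloxy)acetophenone (chain C1–C2) adds to (S)-14-(benzyloxy)pentadecanal (chain C3–C17), forming the C2–C3 bond.
- The aldehyde comes from dodecane-1,12-diol (C12) and (S)-propylene oxide (C3, the source of the only stereocentre) by monobromination, silylation, copper-catalysed Grignard epoxide opening, benzylation, desilylation and oxidation.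
- No ring is formed in the route; the benzene ring is bought with the acetophenone.

Assumption: the target is read as 5-[(16S)-16-hydroxyheptadecyl]benzene-1,3-diol, with 15 CH2 groups between the arene and the (S)-carbinol carbon; protecting-group reagents and bases are treated as reagents and are not numbered.

**Route**

Step 1
Reactants: 1 dodecane-1,12-diol
Product: 2 12-bromododecan-1-ol
Conditions: 48% aq HBr (1.2 equiv), toluene, reflux, 24 h
Reagents that add atoms: hydrogen bromide, Br
Why: In the two-phase HBr/toluene system the monobromide passes into toluene as it forms, so SN2 substitution of one protonated hydroxyl stops at the bromo alcohol (nucleophilic substitution, desymmetrisation of a diol).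

Step 2
Reactants: 2 12-bromododecan-1-ol
Product: 3 [(12-bromododecyl)oxy](tert-butyl)dimethylsilane
Conditions: TBSCl, imidazole, DMF, rt
Reagents that add atoms: tert-butylchlorodimethylsilane (TBSCl), CC(C)(C)[Si](C)(C)Cl
Why: Standard silylation of a primary alcohol gives a silyl ether that tolerates the Grignard chemistry of step 3.

Step 3
Reactants: 3 [(12-bromododecyl)oxy](tert-butyl)dimethylsilane, 4 (S)-propylene oxide [(2S)-2-methyloxirane]
Product: 6 (2S)-15-[(tert-butyldimethylsilyl)oxy]pentadecan-2-ol, via Grignard reagent 5 (not isolated)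
Conditions: Mg, I2 (cat.), THF, 40 °C; then CuI (10 mol %), 4, −30 → 0 °C; sat. aq NH4Cl
Reagents that add atoms: none
Why: Under CuI catalysis Grignard reagent 5 opens the epoxide by SN2 attack at the unsubstituted CH2, so the C–O stereocentre of 4 is carried over untouched as the (S)-carbinol (copper-catalysed Grignard epoxide opening, chiral-pool control).

Step 4
Reactants: 6 (2S)-15-[(tert-butyldimethylsilyl)oxy]pentadecan-2-ol
Product: 8 {[(14S)-14-(benzyloxy)pentadecyl]oxy}(tert-butyl)dimethylsilane, via sodium alkoxide 7 (not isolated)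
Conditions: NaH, BnBr, Bu4NI (cat.), THF, 0 → 50 °C
Reagents that add atoms: benzyl bromide, BrCc1ccccc1
Why: Williamson ether synthesis takes place at oxygen, so no bond to the stereocentre is broken, and the benzyl ether is removed later in the final hydrogenolysis.

Step 5
Reactants: 8 {[(14S)-14-(benzyloxy)pentadecyl]oxy}(tert-butyl)dimethylsilane
Product: 9 (14S)-14-(benzyloxy)pentadecan-1-ol
Conditions: p-TsOH·H2O (10 mol %), MeOH/CH2Cl2, rt
Reagents that add atoms: none
Why: Acid-catalysed methanolysis removes the primary silyl ether while the benzyl ether is inert (silyl transfer to methanol).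

Step 6
Reactants: 9 (14S)-14-(benzyloxy)pentadecan-1-ol
Product: 10 (14S)-14-(benzyloxy)pentadecanal
Conditions: TEMPO (10 mol %), PhI(OAc)2 (1.1 equiv), CH2Cl2, rt
Reagents that add atoms: none
Why: Oxoammonium-mediated oxidation of a primary alcohol stops at the aldehyde in the absence of water and leaves the benzyl ether and the remote stereocentre untouched (TEMPO oxidation).

Step 7
Reactants: 10 (14S)-14-(benzyloxy)pentadecanal, 11 1-[3,5-bis(benzyloxy)phenyl]ethan-1-one
Product: 13 (16S)-16-(benzyloxy)-1-[3,5-bis(benzyloxy)phenyl]-3-hydroxyheptadecan-1-one (both C3 epimers), via lithium enolate 12 (not isolated)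
Conditions: 11, LiN(SiMe3)2, THF, −78 °C, 45 min; then 10, −78 °C, 1 h; AcOH quench at −78 °C
Reagents that add atoms: none
Why: In this directed intermolecular aldol addition the ketone, enolisable at one position only, is fully converted into lithium enolate 12 before the aldehyde is added at −78 °C, which suppresses self-condensation; the new carbinol centre forms unselectively and is removed in step 8.

Step 8
Reactants: 13 (16S)-16-(benzyloxy)-1-[3,5-bis(benzyloxy)phenyl]-3-hydroxyheptadecan-1-one
Product: 15 (2E,16S)-16-(benzyloxy)-1-[3,5-bis(benzyloxy)phenyl]heptadec-2-en-1-one, via β-mesyloxy ketone 14 (not isolated)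
Conditions: MsCl (1.5 equiv), Et3N (4 equiv), CH2Cl2, 0 °C → rt
Reagents that add atoms: none
Why: Mesylation of the β-hydroxyl and E1cB elimination of 14, driven by the acidic α-CH2 of the aryl ketone, give the conjugated enone in its favoured E geometry (aldol dehydration).

Step 9
Reactants: 15 (2E,16S)-16-(benzyloxy)-1-[3,5-bis(benzyloxy)phenyl]heptadec-2-en-1-one
Product: 18 hansfordiol A 5-[(16S)-16-hydroxyheptadecyl]benzene-1,3-diol, via saturated triol ketone 16 (not isolated), via benzylic alcohol 17 (not isolated)
Conditions: H2 (4 atm), 10% Pd/C, EtOH–EtOAc, conc. HCl (cat.), rt → 40 °C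
Reagents that add atoms: none
Why: Catalytic hydrogenation saturates the alkene and cleaves the three O-benzyl bonds to give 16, and under acid the aryl ketone is reduced to 17 and hydrogenolysed to CH2, so all partly reduced species converge on the target; the C16–O bond is not benzylic and stays (S) (hydrogenation and benzylic hydrogenolysis).

**Compound list**

1 | dodecane-1,12-diol | OCCCCCCCCCCCCO | starting material
2 | 12-bromododecan-1-ol | OCCCCCCCCCCCCBr | intermediate
3 | [(12-bromododecyl)oxy](tert-butyl)dimethylsilane | CC(C)(C)[Si](C)(C)OCCCCCCCCCCCCBr | intermediate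
4 | (S)-propylene oxide, (2S)-2-methyloxirane | C[C@H]1CO1 | starting material
5 | {12-[(tert-butyldimethylsilyl)oxy]dodecyl}magnesium bromide (not isolated) | CC(C)(C)[Si](C)(C)OCCCCCCCCCCCC[Mg]Br | intermediate
6 | (2S)-15-[(tert-butyldimethylsilyl)oxy]pentadecan-2-ol | C[C@H](O)CCCCCCCCCCCCCO[Si](C)(C)C(C)(C)C | intermediate
7 | sodium (2S)-15-[(tert-butyldimethylsilyl)oxy]pentadecan-2-olate (not isolated) | C[C@H]([O-])CCCCCCCCCCCCCO[Si](C)(C)C(C)(C)C.[Na+] | intermediate
8 | {[(14S)-14-(benzyloxy)pentadecyl]oxy}(tert-butyl)dimethylsilane | C[C@H](OCc1ccccc1)CCCCCCCCCCCCCO[Si](C)(C)C(C)(C)C | intermediate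
9 | (14S)-14-(benzyloxy)pentadecan-1-ol | C[C@H](OCc1ccccc1)CCCCCCCCCCCCCO | intermediate
10 | (14S)-14-(benzyloxy)pentadecanal | C[C@H](OCc1ccccc1)CCCCCCCCCCCCC=O | intermediate
11 | 1-[3,5-bis(benzyloxy)phenyl]ethan-1-one | CC(=O)c1cc(OCc2ccccc2)cc(OCc2ccccc2)c1 | starting material
12 | lithium 1-[3,5-bis(benzyloxy)phenyl]ethen-1-olate (not isolated) | C=C(O[Li])c1cc(OCc2ccccc2)cc(OCc2ccccc2)c1 | intermediate
13 | (16S)-16-(benzyloxy)-1-[3,5-bis(benzyloxy)phenyl]-3-hydroxyheptadecan-1-one (both C3 epimers) | C[C@H](OCc1ccccc1)CCCCCCCCCCCCC(O)CC(=O)c1cc(OCc2ccccc2)cc(OCc2ccccc2)c1 | intermediate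
14 | (16S)-16-(benzyloxy)-1-[3,5-bis(benzyloxy)phenyl]-1-oxoheptadecan-3-yl methanesulfonate (not isolated) | C[C@H](OCc1ccccc1)CCCCCCCCCCCCC(OS(C)(=O)=O)CC(=O)c1cc(OCc2ccccc2)cc(OCc2ccccc2)c1 | intermediate
15 | (2E,16S)-16-(benzyloxy)-1-[3,5-bis(benzyloxy)phenyl]heptadec-2-en-1-one | C[C@H](OCc1ccccc1)CCCCCCCCCCCC/C=C/C(=O)c1cc(OCc2ccccc2)cc(OCc2ccccc2)c1 | intermediate
16 | (16S)-1-(3,5-dihydroxyphenyl)-16-hydroxyheptadecan-1-one (not isolated) | C[C@H](O)CCCCCCCCCCCCCCC(=O)c1cc(O)cc(O)c1 | intermediate
17 | (16S)-1-(3,5-dihydroxyphenyl)heptadecane-1,16-diol (both C1 epimers, not isolated) | C[C@H](O)CCCCCCCCCCCCCCC(O)c1cc(O)cc(O)c1 | intermediate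
18 | hansfordiol A, 5-[(16S)-16-hydroxyheptadecyl]benzene-1,3-diol | C[C@H](O)CCCCCCCCCCCCCCCc1cc(O)cc(O)c1 | target

**Summary**

Total step count: 9. Longest linear sequence: 9 steps (1 → 18); compounds 4 and 11 are bought and enter in steps 3 and 7.

Steps most likely to fail:

Step 3 (Grignard formation from the long-chain bromide and epoxide opening). The risks are Wurtz homocoupling and bromohydrin formation. The fallback sets out from bromide 3 and comes back at alcohol 6. Bromide 3 is heated with PhSO2Na in DMF (60 °C) to give the sulfone tert-butyldimethyl{[12-(phenylsulfonyl)dodecyl]oxy}silane F1. F1 is treated with n-BuLi (THF, −78 °C) and then with epoxide 4 and BF3·OEt2, again attacking the unsubstituted CH2, to give the hydroxy sulfone (2S)-15-[(tert-butyldimethylsilyl)oxy]-4-(phenylsulfonyl)pentadecan-2-ol F2 as both C4 epimers. Reductive desulfonylation (6% Na/Hg, Na2HPO4, MeOH, −20 °C → rt) then gives 6 with the stereocentre unchanged.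

Step 7 (the aldol addition). The risks are enolisation of the aldehyde, retro-aldol on work-up and incomplete conversion. The fallback sets out from ketone 11 and comes back at aldol 13. Ketone 11 is converted with Me3SiOTf/Et3N (CH2Cl2, 0 °C) into the silyl enol ether {[1-(3,5-bis(benzyloxy)phenyl)ethenyl]oxy}trimethylsilane F3. F3 is added to aldehyde 10 under BF3·OEt2 activation (CH2Cl2, −78 °C, aqueous work-up) in a Mukaiyama aldol addition, which runs under Lewis-acidic, non-basic conditions and gives 13.

Step 9 (one-pot reduction of the aryl ketone to CH2). The risk is stalling at ketone 16 or alcohol 17. The fallback sets out from enone 15 and comes back at target 18. Enone 15 is hydrogenated without acid (H2 1 atm, 10% Pd/C, EtOAc, rt, stopped once the alkene and benzyl groups are gone) and ketone 16 is isolated. Heating 16 with N2H4·H2O in diethylene glycol (130 °C) gives the hydrazone 5-[(16S)-1-hydrazinylidene-16-hydroxyheptadecyl]benzene-1,3-diol F4. KOH is then added and the mixture heated to 200 °C (Wolff–Kishner reduction, Huang-Minlon procedure), which expels N2 and gives 18. The hydrazone is formed before the strong heating so that no ketone is left to exchange hydride with the secondary alkoxide.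

Further compounds
F1 | step 3 | tert-butyldimethyl{[12-(phenylsulfonyl)dodecyl]oxy}silane | CC(C)(C)[Si](C)(C)OCCCCCCCCCCCCS(=O)(=O)c1ccccc1
F2 | step 3 | (2S)-15-[(tert-butyldimethylsilyl)oxy]-4-(phenylsulfonyl)pentadecan-2-ol (both C4 epimers) | C[C@H](O)CC(S(=O)(=O)c1ccccc1)CCCCCCCCCCCO[Si](C)(C)C(C)(C)C
F3 | step 7 | {[1-(3,5-bis(benzyloxy)phenyl)ethenyl]oxy}trimethylsilane | C=C(O[Si](C)(C)C)c1cc(OCc2ccccc2)cc(OCc2ccccc2)c1
F4 | step 9 | 5-[(16S)-1-hydrazinylidene-16-hydroxyheptadecyl]benzene-1,3-diol | C[C@H](O)CCCCCCCCCCCCCCC(=NN)c1cc(O)cc(O)c1
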